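**Retrosynthetic overview**
- The 14-membered lactone is the only ring and is closed late, by a SmI2 Reformatsky C2–C3 bond formation between a C13 2-bromopropanoate and a C3 aldehyde; oxidation to the β-keto lactone and global desilylation finish the synthesis.
- C11–C15: nickel-catalysed reductive coupling of a 2-substituted 1,3-enyne with propanal gives the (E)-diene carbinol; C13 is then fixed by oxidation and CBS reduction.
- C8–C10: rhodium/BINAP conjugate addition of a C7 alkenylboronate to pent-3-en-2-one sets C8; the methyl ketone becomes the enyne through a kinetic enol triflate and Sonogashira coupling.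
- C6=C7: zirconium-catalysed methylalumination of a terminal alkyne.
- C3–C5 with the C4 tertiary carbinol (key step): dearomatising, auxiliary-controlled Birch reductive propargylation of a furan-2-carboxamide; the dihydrofuran is then cut down by allylic oxidation and oxidative cleavage to C4–OH and C4–CH2OH.

Labels: C1–C13 follow the lactone (C1 = lactone C=O, C2 = CHMe, C3 = ketone, C4 = carbinol carbon, C13 = O-bearing CH–Et). Xc = trans-2,5-bis(methoxymethyl)pyrrolidin-1-yl.

Assumptions: (i) the auxiliary is taken as whichever enantiomer gives the (R) quaternary carbon in step 2. (ii) C2 lies between two carbonyls and is configurationally labile; the (2R) epimer of the target is taken to be the thermodynamically preferred one in the macrocycle.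

**Step 1**
Reactants: 1 furan-2-carbonyl chloride; 2 trans-2,5-bis(methoxymethyl)pyrrolidine (the enantiomer that furnishes (2R)-6)
Product: 3 furan-2-yl(Xc)methanone
Conditions: Et3N, DMAP (cat.), CH2Cl2, 0 °C → rt
Reagents that add atoms: none
Why: Simple N-acylation of the secondary amine by the acid chloride attaches the C2-symmetric auxiliary that directs the next step; no stereocentre is formed.

**Step 2**
Reactants: 3 furan-2-yl(Xc)methanone; 4 (3-bromoprop-1-yn-1-yl)trimethylsilane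
Product: 6 [(2R)-2-[3-(trimethylsilyl)prop-2-yn-1-yl]-2,5-dihydrofuran-2-yl](Xc)methanone, via sodium enolate 5 (not isolated)
Conditions: Na, NH3(l)/THF, −78 °C; isoprene; then 4, −78 → −40 °C
Reagents that add atoms: none
Why: Dearomatising Birch reductive alkylation of a 2-furamide (two-electron reduction and protonation at C5 give the exocyclic amide enolate), which is alkylated at the former furan C2 on the face left open by the auxiliary, setting the quaternary carbon that becomes C4.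

**Step 3**
Reactants: 6 [(2R)-2-[3-(trimethylsilyl)prop-2-yn-1-yl]-2,5-dihydrofuran-2-yl](Xc)methanone
Product: 7 (5R)-5-(Xc-carbonyl)-5-[3-(trimethylsilyl)prop-2-yn-1-yl]furan-2(5H)-one
Conditions: CrO3, 3,5-dimethylpyrazole, CH2Cl2, −20 °C
Reagents that add atoms: chromium trioxide, O=[Cr](=O)=O
Why: Allylic oxidation of the only allylic, O-activated CH2 of the 2,5-dihydrofuran gives the butenolide, so that the ring oxygen can later leave as an ester instead of an ether; the quaternary centre has no hydrogen and is untouched.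

**Step 4**
Reactants: 7 (5R)-5-(Xc-carbonyl)-5-[3-(trimethylsilyl)prop-2-yn-1-yl]furan-2(5H)-one
Product: 10 (2R)-2-hydroxy-2-(hydroxymethyl)-1-Xc-pent-4-yn-1-one, via formyl glyoxylate ester 8 (not isolated), via glycolate ester 9 (not isolated)
Conditions: OsO4 (2 mol%), NaIO4, 2,6-lutidine, dioxane/H2O, rt; then NaBH4, MeOH, 0 °C; then K2CO3 (cat.), MeOH, rt
Reagents that add atoms: osmium tetroxide, O=[Os](=O)(=O)=O; sodium periodate, [Na+].[O-]I(=O)(=O)=O
Why: Lemieux–Johnson cleavage of the butenolide C=C (the alkyne is inert to OsO4) leaves one carbon on C4 as an aldehyde and the ring oxygen as a glyoxylate ester; borohydride reduction and methanolysis then free the C4–CH2OH, the tertiary C4–OH and the terminal alkyne without touching the stereocentre.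

**Step 5**
Reactants: 10 (2R)-2-hydroxy-2-(hydroxymethyl)-1-Xc-pent-4-yn-1-one
Product: 11 (2R)-2-[(triethylsilyl)oxy]-2-{[(triethylsilyl)oxy]methyl}-1-Xc-pent-4-yn-1-one
Conditions: Et3SiOTf, 2,6-lutidine, CH2Cl2, −78 → 0 °C
Reagents that add atoms: triethylsilyl trifluoromethanesulfonate, CC[Si](CC)(CC)OS(=O)(=O)C(F)(F)F
Why: Silyl triflate silylation protects both the primary and the hindered tertiary hydroxyl as fluoride-labile ethers that survive the organometallic steps and keep the C4 oxygen from lactonising onto C1 later.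

**Step 6**
Reactants: 11 (2R)-2-[(triethylsilyl)oxy]-2-{[(triethylsilyl)oxy]methyl}-1-Xc-pent-4-yn-1-one
Product: 13 (2R,4E)-4-methyl-5-(4,4,5,5-tetramethyl-1,3,2-dioxaborolan-2-yl)-2-[(triethylsilyl)oxy]-2-{[(triethylsilyl)oxy]methyl}-1-Xc-pent-4-en-1-one, via alkenylalane 12 (not isolated)
Conditions: AlMe3, Cp2ZrCl2 (20 mol%), CH2Cl2, 0 °C → rt; then MeOBpin, 0 °C → rt
Reagents that add atoms: trimethylaluminium, C[Al](C)C; 2-methoxy-4,4,5,5-tetramethyl-1,3,2-dioxaborolane, COB1OC(C)(C)C(C)(C)O1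
Why: Negishi zirconium-catalysed syn-methylalumination of the terminal alkyne places methyl on C6 and aluminium on C7 cis to each other, and Al-to-B exchange with retention gives the (E)-alkenylboronate that fixes the C6=C7 geometry.

**Step 7**
Reactants: 13 (2R,4E)-4-methyl-5-(pinacolboryl)-2-[(triethylsilyl)oxy]-2-{[(triethylsilyl)oxy]methyl}-1-Xc-pent-4-en-1-one; 14 (3E)-pent-3-en-2-one
Product: 15 (2R,4E,6S)-4,6-dimethyl-2-[(triethylsilyl)oxy]-2-{[(triethylsilyl)oxy]methyl}-1-Xc-non-4-ene-1,8-dione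
Conditions: [RhCl(C2H4)2]2 (2.5 mol%), (R)-BINAP, KOH (10 mol%), dioxane/H2O (10:1), 40 °C
Reagents that add atoms: none
Why: Hayashi–Miyaura rhodium-catalysed asymmetric 1,4-addition of the alkenylboronate to the enone forms the C7–C8 bond with retention of alkene geometry, and (R)-BINAP selects the enone face to set C8 as S under catalyst control (the C4 centre is remote).

**Step 8**
Reactants: 15 (2R,4E,6S)-4,6-dimethyl-2-[(triethylsilyl)oxy]-2-{[(triethylsilyl)oxy]methyl}-1-Xc-non-4-ene-1,8-dione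
Product: 17 (4S,6E,8R)-4,6-dimethyl-9-oxo-9-Xc-8-[(triethylsilyl)oxy]-8-{[(triethylsilyl)oxy]methyl}nona-1,6-dien-2-yl trifluoromethanesulfonate, via potassium enolate 16 (not isolated)
Conditions: KN(SiMe3)2, THF, −78 °C; then PhNTf2, −78 → 0 °C
Reagents that add atoms: N-phenylbis(trifluoromethanesulfonimide), O=S(=O)(N(c1ccccc1)S(=O)(=O)C(F)(F)F)C(F)(F)F
Why: Kinetic deprotonation of the methyl ketone on the methyl side and O-triflation give the 2-triflyloxy-1-alkene that carries the future C10 exocyclic methylene; the amide has no α-hydrogen and C8 is not adjacent to the enolate.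

**Step 9**
Reactants: 17 (4S,6E,8R)-enol triflate; 18 tert-butyldimethyl(prop-2-yn-1-yloxy)silane
Product: 19 (2R,4E,6S)-11-{[tert-butyl(dimethyl)silyl]oxy}-4,6-dimethyl-8-methylidene-2-[(triethylsilyl)oxy]-2-{[(triethylsilyl)oxy]methyl}-1-Xc-undec-4-en-9-yn-1-one
Conditions: Pd(PPh3)4 (5 mol%), CuI (10 mol%), i-Pr2NH, THF, rt
Reagents that add atoms: none
Why: Sonogashira coupling of the alkenyl triflate with the terminal alkyne builds the 2-substituted 1,3-enyne (C10–C11–C12 plus the protected C12 hydroxymethyl carbon) without touching any stereocentre.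

**Step 10**
Reactants: 19 (2R,4E,6S)-enyne; 20 propanal
Product: 21 (2R,4E,6S,9E)-10-({[tert-butyl(dimethyl)silyl]oxy}methyl)-11-hydroxy-4,6-dimethyl-8-methylidene-2-[(triethylsilyl)oxy]-2-{[(triethylsilyl)oxy]methyl}-1-Xc-trideca-4,9-dien-1-one (both C11 epimers)
Conditions: Ni(cod)2 (10 mol%), PBu3 (20 mol%), Et3B, toluene, rt
Reagents that add atoms: none
Why: Nickel-catalysed reductive alkyne–aldehyde coupling of a 1,3-enyne forms the C–C bond at the alkyne carbon distal to the alkene and adds H and the carbinol carbon syn, which gives the (E)-C11=C12 geometry with the silyloxymethyl group cis to C10; the carbinol (C13) is formed unselectively and is corrected in the next two steps.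

**Step 11**
Reactants: 21 dienyl carbinol (both C11 epimers)
Product: 22 (2R,4E,6S,9E)-10-({[tert-butyl(dimethyl)silyl]oxy}methyl)-4,6-dimethyl-8-methylidene-2-[(triethylsilyl)oxy]-2-{[(triethylsilyl)oxy]methyl}-1-Xc-trideca-4,9-diene-1,11-dione
Conditions: MnO2, CH2Cl2, rt
Reagents that add atoms: none
Why: Chemoselective MnO2 oxidation of the allylic alcohol converges both epimers on one dienone without isomerising the trisubstituted alkene.

**Step 12**
Reactants: 22 dienone
Product: 23 (2R,4E,6S,9E,11S)-10-({[tert-butyl(dimethyl)silyl]oxy}methyl)-11-hydroxy-4,6-dimethyl-8-methylidene-2-[(triethylsilyl)oxy]-2-{[(triethylsilyl)oxy]methyl}-1-Xc-trideca-4,9-dien-1-one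
Conditions: (R)-2-methyl-CBS-oxazaborolidine (20 mol%), catecholborane, toluene, −78 °C
Reagents that add atoms: none
Why: Corey–Bakshi–Shibata reduction of the α-substituted enone, with the alkenyl group as the large substituent, gives the (S)-carbinol (C13) under catalyst control; catecholborane leaves the alkenes and the tertiary amide alone.

**Step 13**
Reactants: 23 (11S)-hydroxy amide
Product: 24 (2R,4E,6S,9E,11S)-10-({[tert-butyl(dimethyl)silyl]oxy}methyl)-11-hydroxy-4,6-dimethyl-8-methylidene-2-[(triethylsilyl)oxy]-2-{[(triethylsilyl)oxy]methyl}trideca-4,9-dienal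
Conditions: LiAlH(OEt)3, THF, 0 °C; aq. potassium sodium tartrate
Reagents that add atoms: none
Why: Partial reduction of the tertiary amide stops at the O-aluminated hemiaminal, which collapses on work-up to the C3 aldehyde and releases auxiliary 2; C4 has no hydrogen and cannot epimerise.

**Step 14**
Reactants: 24 hydroxy aldehyde; 25 2-bromopropanoyl bromide (racemic)
Product: 26 (3S,4E,8S,9E,12R)-4-({[tert-butyl(dimethyl)silyl]oxy}methyl)-8,10-dimethyl-6-methylidene-13-oxo-12-[(triethylsilyl)oxy]-12-{[(triethylsilyl)oxy]methyl}trideca-4,9-dien-3-yl 2-bromopropanoate (both epimers at the CHBr carbon)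
Conditions: pyridine, CH2Cl2, −20 °C
Reagents that add atoms: none
Why: O-acylation of the secondary allylic alcohol by the acid bromide brings in C1, C2 and the C2 methyl; the aldehyde is inert and the CHBr centre is deliberately left unselective.

**Step 15**
Reactants: 26 bromo ester aldehyde
Product: 27 (5R,7E,9S,12E,14S)-13-({[tert-butyl(dimethyl)silyl]oxy}methyl)-14-ethyl-4-hydroxy-3,7,9-trimethyl-11-methylidene-5-[(triethylsilyl)oxy]-5-{[(triethylsilyl)oxy]methyl}-1-oxacyclotetradeca-7,12-dien-2-one (C3/C4 epimers)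
Conditions: SmI2, THF (0.002 M), −78 → 0 °C
Reagents that add atoms: none
Why: Samarium Reformatsky macrocyclisation (the samarium enolate from the α-bromo ester adds to the non-enolisable aldehyde at high dilution) closes the 14-membered ring at C2–C3; the two new centres need no control because one is oxidised and the other equilibrated next.

**Step 16**
Reactants: 27 β-hydroxy lactone
Product: 28 (3R,5R,7E,9S,12E,14S)-13-({[tert-butyl(dimethyl)silyl]oxy}methyl)-14-ethyl-3,7,9-trimethyl-11-methylidene-5-[(triethylsilyl)oxy]-5-{[(triethylsilyl)oxy]methyl}-1-oxacyclotetradeca-7,12-diene-2,4-dione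
Conditions: Dess–Martin periodinane, pyridine, CH2Cl2, 0 °C → rt
Reagents that add atoms: none
Why: Dess–Martin oxidation of the hindered secondary alcohol gives the β-keto lactone, whose C2 epimerises through the enol to the assumed more stable (2R) configuration.

**Step 17**
Reactants: 28 protected β-keto lactone
Product: 29 (3R,5R,7E,9S,12E,14S)-14-ethyl-5-hydroxy-5,13-bis(hydroxymethyl)-3,7,9-trimethyl-11-methylidene-1-oxacyclotetradeca-7,12-diene-2,4-dione
Conditions: HF·pyridine, pyridine, THF, 0 °C → rt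
Reagents that add atoms: none
Why: Buffered fluoride desilylation removes all three silyl ethers without base, which avoids attack of the freed C4–OH on the lactone carbonyl and ionisation of the allylic ester, and leaves every stereocentre intact.

**Compound list**
1 | furan-2-carbonyl chloride | O=C(Cl)c1ccco1 | starting material
2 | trans-2,5-bis(methoxymethyl)pyrrolidine (one enantiomer; auxiliary stereocentres left unspecified in the SMILES throughout) | COCC1CCC(COC)N1 | starting material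
3 | furan-2-yl[trans-2,5-bis(methoxymethyl)pyrrolidin-1-yl]methanone | COCC1CCC(COC)N1C(=O)c2ccco2 | intermediate
4 | (3-bromoprop-1-yn-1-yl)trimethylsilane | C[Si](C)(C)C#CCBr | starting material
5 | sodium [trans-2,5-bis(methoxymethyl)pyrrolidin-1-yl](furan-2(5H)-ylidene)methanolate | COCC1CCC(COC)N1C([O-])=C2OCC=C2.[Na+] | intermediate
6 | [(2R)-2-[3-(trimethylsilyl)prop-2-yn-1-yl]-2,5-dihydrofuran-2-yl][trans-2,5-bis(methoxymethyl)pyrrolidin-1-yl]methanone | COCC1CCC(COC)N1C(=O)[C@]2(CC#C[Si](C)(C)C)OCC=C2 | intermediate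
7 | (5R)-5-{[trans-2,5-bis(methoxymethyl)pyrrolidin-1-yl]carbonyl}-5-[3-(trimethylsilyl)prop-2-yn-1-yl]furan-2(5H)-one | COCC1CCC(COC)N1C(=O)[C@]2(CC#C[Si](C)(C)C)OC(=O)C=C2 | intermediate
8 | (2R)-2-formyl-1-oxo-1-Xc-5-(trimethylsilyl)pent-4-yn-2-yl oxoacetate | COCC1CCC(COC)N1C(=O)[C@](C=O)(CC#C[Si](C)(C)C)OC(=O)C=O | intermediate
9 | (2R)-2-(hydroxymethyl)-1-oxo-1-Xc-5-(trimethylsilyl)pent-4-yn-2-yl hydroxyacetate | COCC1CCC(COC)N1C(=O)[C@](CO)(CC#C[Si](C)(C)C)OC(=O)CO | intermediate
10 | (2R)-2-hydroxy-2-(hydroxymethyl)-1-[trans-2,5-bis(methoxymethyl)pyrrolidin-1-yl]pent-4-yn-1-one | COCC1CCC(COC)N1C(=O)[C@](CO)(CC#C)O | intermediate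
11 | (2R)-2-[(triethylsilyl)oxy]-2-{[(triethylsilyl)oxy]methyl}-1-Xc-pent-4-yn-1-one | COCC1CCC(COC)N1C(=O)[C@](CO[Si](CC)(CC)CC)(CC#C)O[Si](CC)(CC)CC | intermediate
12 | dimethyl[(1E,4R)-2-methyl-5-oxo-5-Xc-4-[(triethylsilyl)oxy]-4-{[(triethylsilyl)oxy]methyl}pent-1-en-1-yl]alane | COCC1CCC(COC)N1C(=O)[C@](CO[Si](CC)(CC)CC)(C/C(C)=C/[Al](C)C)O[Si](CC)(CC)CC | intermediate
13 | (2R,4E)-4-methyl-5-(4,4,5,5-tetramethyl-1,3,2-dioxaborolan-2-yl)-2-[(triethylsilyl)oxy]-2-{[(triethylsilyl)oxy]methyl}-1-Xc-pent-4-en-1-one | COCC1CCC(COC)N1C(=O)[C@](CO[Si](CC)(CC)CC)(C/C(C)=C/B2OC(C)(C)C(C)(C)O2)O[Si](CC)(CC)CC | intermediate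
14 | (3E)-pent-3-en-2-one | C/C=C/C(C)=O | starting material
15 | (2R,4E,6S)-4,6-dimethyl-2-[(triethylsilyl)oxy]-2-{[(triethylsilyl)oxy]methyl}-1-Xc-non-4-ene-1,8-dione | COCC1CCC(COC)N1C(=O)[C@](CO[Si](CC)(CC)CC)(C/C(C)=C/[C@@H](C)CC(C)=O)O[Si](CC)(CC)CC | intermediate
16 | potassium (4S,6E,8R)-4,6-dimethyl-9-oxo-9-Xc-8-[(triethylsilyl)oxy]-8-{[(triethylsilyl)oxy]methyl}nona-1,6-dien-2-olate | COCC1CCC(COC)N1C(=O)[C@](CO[Si](CC)(CC)CC)(C/C(C)=C/[C@@H](C)CC(=C)[O-])O[Si](CC)(CC)CC.[K+] | intermediate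
17 | (4S,6E,8R)-4,6-dimethyl-9-oxo-9-Xc-8-[(triethylsilyl)oxy]-8-{[(triethylsilyl)oxy]methyl}nona-1,6-dien-2-yl trifluoromethanesulfonate | COCC1CCC(COC)N1C(=O)[C@](CO[Si](CC)(CC)CC)(C/C(C)=C/[C@@H](C)CC(=C)OS(=O)(=O)C(F)(F)F)O[Si](CC)(CC)CC | intermediate
18 | tert-butyldimethyl(prop-2-yn-1-yloxy)silane | C#CCO[Si](C)(C)C(C)(C)C | starting material
19 | (2R,4E,6S)-11-{[tert-butyl(dimethyl)silyl]oxy}-4,6-dimethyl-8-methylidene-2-[(triethylsilyl)oxy]-2-{[(triethylsilyl)oxy]methyl}-1-Xc-undec-4-en-9-yn-1-one | COCC1CCC(COC)N1C(=O)[C@](CO[Si](CC)(CC)CC)(C/C(C)=C/[C@@H](C)CC(=C)C#CCO[Si](C)(C)C(C)(C)C)O[Si](CC)(CC)CC | intermediate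
20 | propanal | CCC=O | starting material
21 | (2R,4E,6S,9E)-10-({[tert-butyl(dimethyl)silyl]oxy}methyl)-11-hydroxy-4,6-dimethyl-8-methylidene-2-[(triethylsilyl)oxy]-2-{[(triethylsilyl)oxy]methyl}-1-Xc-trideca-4,9-dien-1-one (C11 epimers) | COCC1CCC(COC)N1C(=O)[C@](CO[Si](CC)(CC)CC)(C/C(C)=C/[C@@H](C)CC(=C)/C=C(\CO[Si](C)(C)C(C)(C)C)C(O)CC)O[Si](CC)(CC)CC | intermediate
22 | (2R,4E,6S,9E)-10-({[tert-butyl(dimethyl)silyl]oxy}methyl)-4,6-dimethyl-8-methylidene-2-[(triethylsilyl)oxy]-2-{[(triethylsilyl)oxy]methyl}-1-Xc-trideca-4,9-diene-1,11-dione | COCC1CCC(COC)N1C(=O)[C@](CO[Si](CC)(CC)CC)(C/C(C)=C/[C@@H](C)CC(=C)/C=C(\CO[Si](C)(C)C(C)(C)C)C(=O)CC)O[Si](CC)(CC)CC | intermediate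
23 | (2R,4E,6S,9E,11S)-10-({[tert-butyl(dimethyl)silyl]oxy}methyl)-11-hydroxy-4,6-dimethyl-8-methylidene-2-[(triethylsilyl)oxy]-2-{[(triethylsilyl)oxy]methyl}-1-Xc-trideca-4,9-dien-1-one | COCC1CCC(COC)N1C(=O)[C@](CO[Si](CC)(CC)CC)(C/C(C)=C/[C@@H](C)CC(=C)/C=C(\CO[Si](C)(C)C(C)(C)C)[C@H](CC)O)O[Si](CC)(CC)CC | intermediate
24 | (2R,4E,6S,9E,11S)-10-({[tert-butyl(dimethyl)silyl]oxy}methyl)-11-hydroxy-4,6-dimethyl-8-methylidene-2-[(triethylsilyl)oxy]-2-{[(triethylsilyl)oxy]methyl}trideca-4,9-dienal | O=C[C@](CO[Si](CC)(CC)CC)(C/C(C)=C/[C@@H](C)CC(=C)/C=C(\CO[Si](C)(C)C(C)(C)C)[C@H](CC)O)O[Si](CC)(CC)CC | intermediate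
25 | 2-bromopropanoyl bromide (racemic) | CC(Br)C(=O)Br | starting material
26 | (3S,4E,8S,9E,12R)-4-({[tert-butyl(dimethyl)silyl]oxy}methyl)-8,10-dimethyl-6-methylidene-13-oxo-12-[(triethylsilyl)oxy]-12-{[(triethylsilyl)oxy]methyl}trideca-4,9-dien-3-yl 2-bromopropanoate (CHBr epimers) | O=C[C@](CO[Si](CC)(CC)CC)(C/C(C)=C/[C@@H](C)CC(=C)/C=C(\CO[Si](C)(C)C(C)(C)C)[C@H](CC)OC(=O)C(C)Br)O[Si](CC)(CC)CC | intermediate
27 | (5R,7E,9S,12E,14S)-13-({[tert-butyl(dimethyl)silyl]oxy}methyl)-14-ethyl-4-hydroxy-3,7,9-trimethyl-11-methylidene-5-[(triethylsilyl)oxy]-5-{[(triethylsilyl)oxy]methyl}-1-oxacyclotetradeca-7,12-dien-2-one (C3/C4 epimers) | C=C1/C=C(\CO[Si](C)(C)C(C)(C)C)[C@H](CC)OC(=O)C(C)C(O)[C@](O[Si](CC)(CC)CC)(CO[Si](CC)(CC)CC)C/C(C)=C/[C@@H](C)C1 | intermediate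
28 | (3R,5R,7E,9S,12E,14S)-13-({[tert-butyl(dimethyl)silyl]oxy}methyl)-14-ethyl-3,7,9-trimethyl-11-methylidene-5-[(triethylsilyl)oxy]-5-{[(triethylsilyl)oxy]methyl}-1-oxacyclotetradeca-7,12-diene-2,4-dione | C=C1/C=C(\CO[Si](C)(C)C(C)(C)C)[C@H](CC)OC(=O)[C@H](C)C(=O)[C@](O[Si](CC)(CC)CC)(CO[Si](CC)(CC)CC)C/C(C)=C/[C@@H](C)C1 | intermediate
29 | (3R,5R,7E,9S,12E,14S)-14-ethyl-5-hydroxy-5,13-bis(hydroxymethyl)-3,7,9-trimethyl-11-methylidene-1-oxacyclotetradeca-7,12-diene-2,4-dione | C=C1/C=C(\CO)[C@H](CC)OC(=O)[C@H](C)C(=O)[C@](O)(CO)C/C(C)=C/[C@@H](C)C1 | target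

**Totals**
Total step count: 17. Longest linear sequence: 17 steps (1 → 29).

**Steps most likely to fail, with fallbacks**

Step 2 (facial selectivity of the reductive alkylation on a furan with no C3 substituent, and alkylation with a propargylic bromide in ammonia). The fallback sets out from 3 and returns at 6. Compound 3, with Xc of the appropriate hand to deliver (2R)-6 this way, is reduced under the same dissolving-metal conditions but the enolate is protonated, giving the 2,5-dihydrofuran-2-yl(Xc)methanone F1 as a mixture at C2. F1 is then deprotonated with LiN(i-Pr)2/LiCl in THF at −78 °C and alkylated with 4. The dearomatisation and the C–C bond formation are thereby separated, the quaternary centre is set in a discrete lithium amide-enolate alkylation, and the minor epimer can be removed by chromatography because the products are diastereomers.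

Step 13 (partial reduction of a very hindered, α-quaternary tertiary amide). The fallback sets out from 23 and returns at 24. Exhaustive reduction with LiNH2BH3 (THF, 0 → 23 °C) gives the (2S,4E,6S,9E,11S)-10-({[tert-butyl(dimethyl)silyl]oxy}methyl)-4,6-dimethyl-8-methylidene-2-[(triethylsilyl)oxy]-2-{[(triethylsilyl)oxy]methyl}trideca-4,9-diene-1,11-diol F2 and frees 2. The primary alcohol of F2 is then oxidised selectively over the secondary allylic one with TEMPO/PhI(OAc)2 to give 24. The risk to watch in this detour is silyl migration between the two CH2O arms on C4, which would erode the C4 configuration.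

Step 15 (14-membered ring closure by C–C bond formation onto a neopentyl aldehyde). The fallback sets out from 24 and returns at 28, closing the ring at the C1–O bond instead. Oxidation of 24 with NaClO2/NaH2PO4/2-methylbut-2-ene gives the (2R,4E,6S,9E,11S)-10-({[tert-butyl(dimethyl)silyl]oxy}methyl)-11-hydroxy-4,6-dimethyl-8-methylidene-2-[(triethylsilyl)oxy]-2-{[(triethylsilyl)oxy]methyl}trideca-4,9-dienoic acid F3. Activation with carbonyldiimidazole and decarboxylative C-acylation with Mg(O2CCH(CH3)C(O)S-t-Bu)2 gives the S-tert-butyl (4R,6E,8S,11E,13S)-12-({[tert-butyl(dimethyl)silyl]oxy}methyl)-13-hydroxy-2,6,8-trimethyl-10-methylidene-3-oxo-4-[(triethylsilyl)oxy]-4-{[(triethylsilyl)oxy]methyl}pentadeca-6,11-dienethioate F4. Treatment of F4 with AgOCOCF3/Na2HPO4 in THF at high dilution activates the thioester and the C13 hydroxyl lactonises onto it, giving 28 directly.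

Further compounds
F1 | step 2 | (2,5-dihydrofuran-2-yl)[trans-2,5-bis(methoxymethyl)pyrrolidin-1-yl]methanone (C2 epimers) | COCC1CCC(COC)N1C(=O)C2OCC=C2
F2 | step 13 | (2S,4E,6S,9E,11S)-10-({[tert-butyl(dimethyl)silyl]oxy}methyl)-4,6-dimethyl-8-methylidene-2-[(triethylsilyl)oxy]-2-{[(triethylsilyl)oxy]methyl}trideca-4,9-diene-1,11-diol | OC[C@](CO[Si](CC)(CC)CC)(C/C(C)=C/[C@@H](C)CC(=C)/C=C(\CO[Si](C)(C)C(C)(C)C)[C@H](CC)O)O[Si](CC)(CC)CC
F3 | step 15 | (2R,4E,6S,9E,11S)-10-({[tert-butyl(dimethyl)silyl]oxy}methyl)-11-hydroxy-4,6-dimethyl-8-methylidene-2-[(triethylsilyl)oxy]-2-{[(triethylsilyl)oxy]methyl}trideca-4,9-dienoic acid | OC(=O)[C@](CO[Si](CC)(CC)CC)(C/C(C)=C/[C@@H](C)CC(=C)/C=C(\CO[Si](C)(C)C(C)(C)C)[C@H](CC)O)O[Si](CC)(CC)CC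
F4 | step 15 | S-tert-butyl (4R,6E,8S,11E,13S)-12-({[tert-butyl(dimethyl)silyl]oxy}methyl)-13-hydroxy-2,6,8-trimethyl-10-methylidene-3-oxo-4-[(triethylsilyl)oxy]-4-{[(triethylsilyl)oxy]methyl}pentadeca-6,11-dienethioate (C2 epimers) | CC(C(=O)SC(C)(C)C)C(=O)[C@](CO[Si](CC)(CC)CC)(C/C(C)=C/[C@@H](C)CC(=C)/C=C(\CO[Si](C)(C)C(C)(C)C)[C@H](CC)O)O[Si](CC)(CC)CC
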